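**Plan**

- Numbering (indane): C1 is the alkylidene carbon, C8 its benzylidene CH, C2 and C3 the aryl-bearing stereocentres, C3a and C7a the fusion carbons, and ring A the benzo ring with oxygen at C4 and C6.
- Retrosynthesis: after the aryl ether C–O bonds, ring A is cut at C7–C7a, C6–C7, C4–C5 and C3a–C4. Ring A is a 1,3-dioxygenated benzene, the pattern that a vinylketene and an alkoxyacetylene produce, so it can be annulated last onto a cyclopentene that already carries C1, C2, C3 and C8. The cyclopentene is then cut at C1–C7a and C8–aryl (carbopalladation–Suzuki), at C3a=C7a (Wittig) and at C2–C3 (Nicholas alkylation).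
- Forward: the C2–C3 bond joins the two aryl-bearing fragments into an acyclic enyne chain, the five-membered ring closes with its Z-benzylidene, ring A is built, and the ethers are cleaved.
- Stereochemistry: C3 comes from an (S)-4-benzyloxazolidinone auxiliary and C2 from the syn-selective Nicholas alkylation. The Z-alkene comes from syn-carbopalladation followed by retentive coupling. All three pass unchanged through the pericyclic cascade.

Key step: step 12

Assumption: the boron enolate of 9 is taken to react in its chelated form (same face as an oxazolidinone alkylation), and the cobalt-stabilised propargyl cation is taken to equilibrate faster than it is captured, so racemic 5 converges on one diastereomer.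

**Route**

Step 1
Reactants: 1 3,5-dimethoxybenzaldehyde; 2 ethynylmagnesium bromide
Product: 3 rac-1-(3,5-dimethoxyphenyl)prop-2-yn-1-ol
Conditions: 2 (0.5 M in THF), THF, 0 °C to rt; sat. aq. NH4Cl
Reagents that add atoms: none
Why: Grignard 1,2-addition of the alkynyl reagent to the aldehyde is fast and clean, and a racemic carbinol suffices because this centre is ionised in step 5.

Step 2
Reactants: 3 rac-1-(3,5-dimethoxyphenyl)prop-2-yn-1-ol
Product: 4 rac-1,3-dimethoxy-5-(1-methoxyprop-2-yn-1-yl)benzene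
Conditions: NaH (1.1 equiv), MeI, THF, 0 °C to rt
Reagents that add atoms: iodomethane CI
Why: Williamson etherification of the sodium alkoxide installs the methoxy leaving group for cation generation, and one equivalent of NaH leaves the much less acidic alkyne C–H untouched.

Step 3
Reactants: 4 rac-1,3-dimethoxy-5-(1-methoxyprop-2-yn-1-yl)benzene
Product: 5 hexacarbonyldicobalt complex of 4 (Co2(CO)6 bridging the C≡C bond, racemic)
Conditions: Co2(CO)8, CH2Cl2, rt
Reagents that add atoms: dicobalt octacarbonyl O=C=[Co](=C=O)(=C=O)(=C=O)[Co](=C=O)(=C=O)(=C=O)=C=O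
Why: A terminal alkyne displaces two CO ligands of Co2(CO)8 at room temperature to give the stable bridging alkyne complex that is the precursor of a Nicholas cation.

Step 4
Reactants: 6 4-methoxyphenylacetic acid; 7 (S)-4-benzyloxazolidin-2-one
Product: 9 (S)-4-benzyl-3-[2-(4-methoxyphenyl)acetyl]oxazolidin-2-one, via mixed pivalic anhydride 8 (not isolated)
Conditions: PivCl, Et3N, THF, −20 °C; then 7, LiCl, −20 °C to rt
Reagents that add atoms: none
Why: One-pot N-acylation of the oxazolidinone through the mixed pivalic anhydride under Et3N/LiCl is the standard route to N-acyl oxazolidinones and delivers the less hindered arylacetyl group.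

Step 5
Reactants: 9 (S)-4-benzyl-3-[2-(4-methoxyphenyl)acetyl]oxazolidin-2-one; 5 hexacarbonyldicobalt complex of 4
Product: 12 (S)-4-benzyl-3-[(2S,3R)-3-(3,5-dimethoxyphenyl)-2-(4-methoxyphenyl)pent-4-ynoyl]oxazolidin-2-one, via boron enolate 10 (not isolated), via cobalt-complexed adduct 11 (not isolated)
Conditions: 9, Bu2BOTf, iPr2NEt, CH2Cl2, −78 to 0 °C; then 5, Bu2BOTf, −78 to 0 °C; pH 7 buffer; crude 11, Fe(NO3)3·9H2O, EtOH, rt
Reagents that add atoms: none
Why: This is a Nicholas reaction in its Lewis-acid variant with a boron enolate, in which Bu2BOTf ionises the methyl ether of 5 in the presence of the chelated Z enolate 10, the cation adds to the enolate face away from the benzyl group of the auxiliary (sets C3) through an open transition state that favours the syn adduct (sets C2 relative to C3), and Fe(NO3)3 then releases the alkyne oxidatively from cobalt.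

Step 6
Reactants: 12 (S)-4-benzyl-3-[(2S,3R)-3-(3,5-dimethoxyphenyl)-2-(4-methoxyphenyl)pent-4-ynoyl]oxazolidin-2-one
Product: 13 (2S,3R)-3-(3,5-dimethoxyphenyl)-2-(4-methoxyphenyl)pent-4-yn-1-ol
Conditions: LiBH4, MeOH (1.1 equiv), THF, 0 °C
Reagents that add atoms: none
Why: Reductive removal of the oxazolidinone auxiliary with LiBH4 attacks the exocyclic imide carbonyl under conditions too weakly basic to epimerise the α-aryl centre, and the auxiliary should be recoverable.

Step 7
Reactants: 13 (2S,3R)-3-(3,5-dimethoxyphenyl)-2-(4-methoxyphenyl)pent-4-yn-1-ol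
Product: 14 (2S,3R)-3-(3,5-dimethoxyphenyl)-2-(4-methoxyphenyl)pent-4-ynal
Conditions: Dess–Martin periodinane, NaHCO3, CH2Cl2, 0 °C to rt; used at once
Reagents that add atoms: none
Why: Buffered Dess–Martin oxidation stops at the aldehyde and keeps enolisation of the α-aryl aldehyde to a minimum, provided the crude product is carried on directly.

Step 8
Reactants: 15 1-(triphenyl-λ5-phosphanylidene)propan-2-one
Product: 17 1-bromo-1-(triphenyl-λ5-phosphanylidene)propan-2-one, via bromophosphonium bromide 16 (not isolated)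
Conditions: Br2 (1.0 equiv), CH2Cl2, 0 °C; then aq. NaOH
Reagents that add atoms: bromine BrBr
Why: Electrophilic bromination of the stabilised ylide gives the α-bromophosphonium salt, which aqueous base deprotonates to the α-bromo ylide.

Step 9
Reactants: 14 (2S,3R)-3-(3,5-dimethoxyphenyl)-2-(4-methoxyphenyl)pent-4-ynal; 17 1-bromo-1-(triphenyl-λ5-phosphanylidene)propan-2-one
Product: 18 (3Z,5R,6R)-3-bromo-6-(3,5-dimethoxyphenyl)-5-(4-methoxyphenyl)oct-3-en-7-yn-2-one
Conditions: PhMe, 70 °C
Reagents that add atoms: none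
Why: Wittig olefination with the doubly stabilised, non-basic ylide should place the acetyl group trans to the chain, so that bromine is cis to C3 (Z) as ring closure requires, without epimerising the aldehyde.

Step 10
Reactants: 18 (3Z,5R,6R)-3-bromo-6-(3,5-dimethoxyphenyl)-5-(4-methoxyphenyl)oct-3-en-7-yn-2-one; 19 4-methoxyphenylboronic acid
Product: 20 1-[(3S,4S,5Z)-4-(3,5-dimethoxyphenyl)-3-(4-methoxyphenyl)-5-[(4-methoxyphenyl)methylidene]cyclopent-1-en-1-yl]ethan-1-one
Conditions: Pd(PPh3)4 (5 mol %), K2CO3, dioxane/H2O, 0.02 M, 60 °C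
Reagents that add atoms: none
Why: In this carbopalladation–Suzuki–Miyaura domino sequence zerovalent palladium inserts into the C–Br bond, the alkenyl divalent palladium species adds syn across the tethered terminal alkyne (5-exo-dig, forms C1–C7a), and retentive coupling with the boronic acid leaves the new aryl group cis to C7a, which is the Z-benzylidene.

Step 11
Reactants: 20 1-[(3S,4S,5Z)-4-(3,5-dimethoxyphenyl)-3-(4-methoxyphenyl)-5-[(4-methoxyphenyl)methylidene]cyclopent-1-en-1-yl]ethan-1-one
Product: 22 2-diazo-1-[(3S,4S,5Z)-4-(3,5-dimethoxyphenyl)-3-(4-methoxyphenyl)-5-[(4-methoxyphenyl)methylidene]cyclopent-1-en-1-yl]ethan-1-one, via trifluoroacetyl diketone 21 (not isolated)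
Conditions: LiN(SiMe3)2, THF, −78 °C; CF3CO2CH2CF3, −78 °C; 5% aq. HCl; crude 21, 4-acetamidobenzenesulfonyl azide, Et3N, H2O (1 equiv), MeCN, rt
Reagents that add atoms: 4-acetamidobenzenesulfonyl azide CC(=O)Nc1ccc(cc1)S(=O)(=O)N=[N+]=[N-]
Why: In this detrifluoroacetylative diazo transfer (Regitz type, the standard entry to α,β-unsaturated diazomethyl ketones) the amide base removes a methyl proton kinetically at −78 °C in preference to the hindered tertiary hydrogen at C3, Claisen condensation gives diketone 21, and the sulfonyl azide transfers N2 to the activated methylene with loss of the trifluoroacetyl group.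

Step 12
Reactants: 22 2-diazo-1-[(3S,4S,5Z)-4-(3,5-dimethoxyphenyl)-3-(4-methoxyphenyl)-5-[(4-methoxyphenyl)methylidene]cyclopent-1-en-1-yl]ethan-1-one; 23 ethoxyacetylene
Product: 28 (1Z,2S,3S)-2-(3,5-dimethoxyphenyl)-6-ethoxy-3-(4-methoxyphenyl)-1-[(4-methoxyphenyl)methylidene]-2,3-dihydro-1H-inden-4-ol, via vinylketene 24 (not isolated), via cyclobutenone 25 (not isolated), via dienylketene 26 (not isolated), via cyclohexadienone 27 (not isolated)
Conditions: 23 (3 equiv, hexane solution), degassed ClCH2CH2Cl, blue LEDs (450 nm), borosilicate glass, 20 °C; then 80 °C, dark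
Reagents that add atoms: none
Why: Visible-light excitation of the diazo ketone expels N2 and the cyclopentenyl carbon migrates (Wolff rearrangement, C7–C7a) to vinylketene 24, whose electrophilic ketene carbon is attacked by the unsubstituted, nucleophilic terminus of 23, so the [2+2] cycloaddition (C4–C5 and C6–C7) to cyclobutenone 25 can only put the ethoxy group on C6. On heating, 25 opens by reversible 4π electrocyclic cleavage to dienylketene 26, and ring A closes by a 6π disrotatory electrocyclisation that forms C3a–C4 and gives dienone 27, which enolises to the C4 phenol. The closest known reaction is the Danheiser benzannulation in its photochemical diazo ketone version, which accepts alkoxy- and siloxyacetylenes. No stereocentre is created, and C2, C3 and the exocyclic alkene are spectators in these neutral, base-free steps. The step needs the 4,6-oxygen pattern, ring closure onto C3a only, and survival of the Z-benzylidene: the first is fixed by ketene/ynol ether polarity, the second by the fact that only C7a=C3a is linearly conjugated with the ketene (C1=C8 is cross-conjugated). The third is secured by irradiating only the long-wavelength n–π* band of the diazo ketone, where the vinylketene and the stilbene-type product should not absorb, and by running the thermal stage in the dark.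

Step 13
Reactants: 28 (1Z,2S,3S)-2-(3,5-dimethoxyphenyl)-6-ethoxy-3-(4-methoxyphenyl)-1-[(4-methoxyphenyl)methylidene]-2,3-dihydro-1H-inden-4-ol
Product: 29 (1Z,2S,3S)-2-(3,5-dihydroxyphenyl)-3-(4-hydroxyphenyl)-1-[(4-hydroxyphenyl)methylidene]-2,3-dihydro-1H-indene-4,6-diol
Conditions: BBr3 (excess), CH2Cl2, −78 to 0 °C, dark; poured into ice-cold aq. NaHCO3
Reagents that add atoms: none
Why: Lewis-acid ether cleavage with BBr3 removes aryl methyl and ethyl groups as the alkyl bromides (the usual last step for permethylated resveratrol dimers), and low temperature, exclusion of light and a cold bicarbonate quench limit the exposure of the electron-rich Z-alkene to HBr.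

**Compound list**

1 | 3,5-dimethoxybenzaldehyde | COc1cc(C=O)cc(OC)c1 | starting material
2 | ethynylmagnesium bromide | C#C[Mg]Br | starting material
3 | rac-1-(3,5-dimethoxyphenyl)prop-2-yn-1-ol | COc1cc(cc(OC)c1)C(O)C#C | intermediate
4 | rac-1,3-dimethoxy-5-(1-methoxyprop-2-yn-1-yl)benzene | COc1cc(cc(OC)c1)C(OC)C#C | intermediate
5 | hexacarbonyldicobalt complex of 4 (Co2(CO)6 bridging the alkyne, racemic) | COC(c1cc(OC)cc(OC)c1)C12[CH]3[Co]1(=C=O)(=C=O)(=C=O)[Co]23(=C=O)(=C=O)=C=O | intermediate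
6 | 4-methoxyphenylacetic acid | COc1ccc(CC(=O)O)cc1 | starting material
7 | (S)-4-benzyloxazolidin-2-one | O=C1N[C@@H](Cc2ccccc2)CO1 | starting material
8 | 2-(4-methoxyphenyl)acetic pivalic anhydride (not isolated) | COc1ccc(CC(=O)OC(=O)C(C)(C)C)cc1 | intermediate
9 | (S)-4-benzyl-3-[2-(4-methoxyphenyl)acetyl]oxazolidin-2-one | COc1ccc(CC(=O)N2[C@@H](Cc3ccccc3)COC2=O)cc1 | intermediate
10 | Z dibutylboron enolate of 9 (not isolated) | COc1ccc(/C=C(\OB(CCCC)CCCC)N2[C@@H](Cc3ccccc3)COC2=O)cc1 | intermediate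
11 | hexacarbonyldicobalt complex of 12 (not isolated) | O=C([C@H](c1ccc(OC)cc1)[C@@H](c1cc(OC)cc(OC)c1)C12[CH]3[Co]1(=C=O)(=C=O)(=C=O)[Co]23(=C=O)(=C=O)=C=O)N1[C@@H](Cc2ccccc2)COC1=O | intermediate
12 | (S)-4-benzyl-3-[(2S,3R)-3-(3,5-dimethoxyphenyl)-2-(4-methoxyphenyl)pent-4-ynoyl]oxazolidin-2-one | O=C([C@H](c1ccc(OC)cc1)[C@@H](c1cc(OC)cc(OC)c1)C#C)N1[C@@H](Cc2ccccc2)COC1=O | intermediate
13 | (2S,3R)-3-(3,5-dimethoxyphenyl)-2-(4-methoxyphenyl)pent-4-yn-1-ol | OC[C@H](c1ccc(OC)cc1)[C@@H](c1cc(OC)cc(OC)c1)C#C | intermediate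
14 | (2S,3R)-3-(3,5-dimethoxyphenyl)-2-(4-methoxyphenyl)pent-4-ynal | O=C[C@H](c1ccc(OC)cc1)[C@@H](c1cc(OC)cc(OC)c1)C#C | intermediate
15 | 1-(triphenyl-λ5-phosphanylidene)propan-2-one | CC(=O)C=P(c1ccccc1)(c1ccccc1)c1ccccc1 | starting material
16 | (1-bromo-2-oxopropyl)triphenylphosphonium bromide (not isolated) | CC(=O)C(Br)[P+](c1ccccc1)(c1ccccc1)c1ccccc1.[Br-] | intermediate
17 | 1-bromo-1-(triphenyl-λ5-phosphanylidene)propan-2-one | CC(=O)C(Br)=P(c1ccccc1)(c1ccccc1)c1ccccc1 | intermediate
18 | (3Z,5R,6R)-3-bromo-6-(3,5-dimethoxyphenyl)-5-(4-methoxyphenyl)oct-3-en-7-yn-2-one | CC(=O)/C(Br)=C/[C@H](c1ccc(OC)cc1)[C@@H](c1cc(OC)cc(OC)c1)C#C | intermediate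
19 | 4-methoxyphenylboronic acid | COc1ccc(B(O)O)cc1 | starting material
20 | 1-[(3S,4S,5Z)-4-(3,5-dimethoxyphenyl)-3-(4-methoxyphenyl)-5-[(4-methoxyphenyl)methylidene]cyclopent-1-en-1-yl]ethan-1-one | CC(=O)C1=C[C@H](c2ccc(OC)cc2)[C@@H](c2cc(OC)cc(OC)c2)/C1=C/c1ccc(OC)cc1 | intermediate
21 | 4,4,4-trifluoro-1-[cyclopentenyl group of 20]butane-1,3-dione (not isolated) | O=C(CC(=O)C(F)(F)F)C1=C[C@H](c2ccc(OC)cc2)[C@@H](c2cc(OC)cc(OC)c2)/C1=C/c1ccc(OC)cc1 | intermediate
22 | 2-diazo-1-[(3S,4S,5Z)-4-(3,5-dimethoxyphenyl)-3-(4-methoxyphenyl)-5-[(4-methoxyphenyl)methylidene]cyclopent-1-en-1-yl]ethan-1-one | [N-]=[N+]=CC(=O)C1=C[C@H](c2ccc(OC)cc2)[C@@H](c2cc(OC)cc(OC)c2)/C1=C/c1ccc(OC)cc1 | intermediate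
23 | ethoxyacetylene (ethoxyethyne) | CCOC#C | starting material
24 | 2-[cyclopentenyl group of 20]ethen-1-one, the vinylketene (not isolated) | O=C=CC1=C[C@H](c2ccc(OC)cc2)[C@@H](c2cc(OC)cc(OC)c2)/C1=C/c1ccc(OC)cc1 | intermediate
25 | 3-ethoxy-4-[cyclopentenyl group of 20]cyclobut-2-en-1-one, both epimers at the new ring carbon (not isolated) | CCOC1=CC(=O)C1C1=C[C@H](c2ccc(OC)cc2)[C@@H](c2cc(OC)cc(OC)c2)/C1=C/c1ccc(OC)cc1 | intermediate
26 | (3E)-3-ethoxy-4-[cyclopentenyl group of 20]buta-1,3-dien-1-one, the dienylketene (not isolated) | O=C=C/C(OCC)=C\C1=C[C@H](c2ccc(OC)cc2)[C@@H](c2cc(OC)cc(OC)c2)/C1=C/c1ccc(OC)cc1 | intermediate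
27 | cyclohexa-2,4-dienone tautomer of 28 (C4 ketone, hydrogen on C3a, C3a unassigned; C2, C3 and alkene as in 28; not isolated) | O=C1C=C(OCC)C=C2C1[C@H](c1ccc(OC)cc1)[C@@H](c1cc(OC)cc(OC)c1)/C2=C/c1ccc(OC)cc1 | intermediate
28 | (1Z,2S,3S)-2-(3,5-dimethoxyphenyl)-6-ethoxy-3-(4-methoxyphenyl)-1-[(4-methoxyphenyl)methylidene]-2,3-dihydro-1H-inden-4-ol | COc1ccc(/C=C2\c3cc(OCC)cc(O)c3[C@H](c3ccc(OC)cc3)[C@H]2c2cc(OC)cc(OC)c2)cc1 | intermediate
29 | (1Z,2S,3S)-2-(3,5-dihydroxyphenyl)-3-(4-hydroxyphenyl)-1-[(4-hydroxyphenyl)methylidene]-2,3-dihydro-1H-indene-4,6-diol | Oc1ccc(/C=C2\c3cc(O)cc(O)c3[C@H](c3ccc(O)cc3)[C@H]2c2cc(O)cc(O)c2)cc1 | target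

**Totals**

Total step count: 13 steps.
Longest linear sequence: 11 steps (steps 1–3, 5–7, 9–13).

**Steps most likely to fail**

Step 12. The dienoyl diazo ketone and the 4-methoxybenzylidene form one conjugated chromophore, so excitation may twist the exocyclic double bond (Z to E scrambling) in competition with nitrogen loss, and the vinylketene may be captured inefficiently. The fallback sets out from 18 and comes back at 28 by postponing the aryl group on C8. Cyclisation–borylation of 18 with bis(pinacolato)diboron (PdCl2(dppf), KOAc, dioxane, 80 °C; the same syn-carbopalladation, then capture by boron) would give alkenyl boronate F1, whose chromophore no longer reaches the visible. The diazo transfer of step 11 would then lead, by way of trifluoroacetyl diketone F2, to diazo ketone F3. Irradiation with 23 and heating as in step 12 would pass through vinylketene F4, cyclobutenone F5, dienylketene F6 and cyclohexadienone F7 to boronate phenol F8. Suzuki–Miyaura coupling of F8 with 4-iodoanisole (Pd(PPh3)4, K2CO3, dioxane/H2O, 60 °C), which proceeds with retention at the alkenyl carbon, would deliver 28.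

Step 10. Intermolecular transmetalation and coupling at the C–Br bond may outrun alkyne insertion, or the terminal alkyne may be consumed by alkynylation or oligomerisation under zerovalent palladium and base. The fallback sets out from 13 and comes back at 20 by fixing the alkene geometry before the ring is closed. Sonogashira coupling of 13 with 4-iodoanisole (PdCl2(PPh3)2, CuI, Et3N) would give aryl alkyne F9. Lindlar semihydrogenation (H2, Pd/CaCO3 poisoned with Pb(OAc)2, quinoline) would give Z-styrene alcohol F10, Dess–Martin oxidation aldehyde F11, and Wittig reaction with 17 bromo dienone F12. An intramolecular Mizoroki–Heck reaction of F12 (Pd(OAc)2, PPh3, Ag2CO3, MeCN, 70 °C) would then close the ring by 5-exo-trig syn-carbopalladation of the Z-styrene. Syn β-hydride elimination of the only available hydrogen (on C1) would leave the aryl group cis to C7a and give 20.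

Step 13. HBr formed from the free C4 phenol and BBr3 may protonate C1 and generate a 4-alkoxybenzyl cation at C8, so the exocyclic double bond may equilibrate from Z to E during ether cleavage. The fallback sets out from 28 and comes back at 29 by correcting the geometry afterwards. The cleavage would be taken to completion regardless of alkene geometry, giving the E-configured hexaphenol F13 where equilibration has occurred. Direct irradiation of F13 (365 nm, degassed MeOH) should drive the mixture towards a photostationary state enriched in the more twisted, more weakly absorbing Z isomer, as is known for stilbenoids. Isomer 29 would be separated by reversed-phase HPLC and F13 recycled.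

**Further compounds**

F1 | step 12 | 1-[(3S,4S,5Z)-4-(3,5-dimethoxyphenyl)-3-(4-methoxyphenyl)-5-[(4,4,5,5-tetramethyl-1,3,2-dioxaborolan-2-yl)methylidene]cyclopent-1-en-1-yl]ethan-1-one | CC(=O)C1=C[C@H](c2ccc(OC)cc2)[C@@H](c2cc(OC)cc(OC)c2)/C1=C/B1OC(C)(C)C(C)(C)O1
F2 | step 12 | 4,4,4-trifluoro-1-[cyclopentenyl group of F1]butane-1,3-dione | O=C(CC(=O)C(F)(F)F)C1=C[C@H](c2ccc(OC)cc2)[C@@H](c2cc(OC)cc(OC)c2)/C1=C/B1OC(C)(C)C(C)(C)O1
F3 | step 12 | 2-diazo-1-[cyclopentenyl group of F1]ethan-1-one | [N-]=[N+]=CC(=O)C1=C[C@H](c2ccc(OC)cc2)[C@@H](c2cc(OC)cc(OC)c2)/C1=C/B1OC(C)(C)C(C)(C)O1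
F4 | step 12 | 2-[cyclopentenyl group of F1]ethen-1-one (vinylketene) | O=C=CC1=C[C@H](c2ccc(OC)cc2)[C@@H](c2cc(OC)cc(OC)c2)/C1=C/B1OC(C)(C)C(C)(C)O1
F5 | step 12 | 3-ethoxy-4-[cyclopentenyl group of F1]cyclobut-2-en-1-one (both epimers at the new ring carbon) | CCOC1=CC(=O)C1C1=C[C@H](c2ccc(OC)cc2)[C@@H](c2cc(OC)cc(OC)c2)/C1=C/B1OC(C)(C)C(C)(C)O1
F6 | step 12 | (3E)-3-ethoxy-4-[cyclopentenyl group of F1]buta-1,3-dien-1-one (dienylketene) | O=C=C/C(OCC)=C\C1=C[C@H](c2ccc(OC)cc2)[C@@H](c2cc(OC)cc(OC)c2)/C1=C/B1OC(C)(C)C(C)(C)O1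
F7 | step 12 | cyclohexa-2,4-dienone tautomer of F8 (C4 ketone, hydrogen on C3a, C3a unassigned) | O=C1C=C(OCC)C=C2C1[C@H](c1ccc(OC)cc1)[C@@H](c1cc(OC)cc(OC)c1)/C2=C/B1OC(C)(C)C(C)(C)O1
F8 | step 12 | (1Z,2S,3S)-2-(3,5-dimethoxyphenyl)-6-ethoxy-3-(4-methoxyphenyl)-1-[(4,4,5,5-tetramethyl-1,3,2-dioxaborolan-2-yl)methylidene]-2,3-dihydro-1H-inden-4-ol | CC1(C)OB(/C=C2\c3cc(OCC)cc(O)c3[C@H](c3ccc(OC)cc3)[C@H]2c2cc(OC)cc(OC)c2)OC1(C)C
F9 | step 10 | (2S,3S)-3-(3,5-dimethoxyphenyl)-2,5-bis(4-methoxyphenyl)pent-4-yn-1-ol | OC[C@H](c1ccc(OC)cc1)[C@@H](c1cc(OC)cc(OC)c1)C#Cc1ccc(OC)cc1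
F10 | step 10 | (2S,3S,4Z)-3-(3,5-dimethoxyphenyl)-2,5-bis(4-methoxyphenyl)pent-4-en-1-ol | OC[C@H](c1ccc(OC)cc1)[C@@H](c1cc(OC)cc(OC)c1)/C=C\c1ccc(OC)cc1
F11 | step 10 | (2S,3S,4Z)-3-(3,5-dimethoxyphenyl)-2,5-bis(4-methoxyphenyl)pent-4-enal | O=C[C@H](c1ccc(OC)cc1)[C@@H](c1cc(OC)cc(OC)c1)/C=C\c1ccc(OC)cc1
F12 | step 10 | (3Z,5R,6S,7Z)-3-bromo-6-(3,5-dimethoxyphenyl)-5,8-bis(4-methoxyphenyl)octa-3,7-dien-2-one | CC(=O)/C(Br)=C/[C@H](c1ccc(OC)cc1)[C@@H](c1cc(OC)cc(OC)c1)/C=C\c1ccc(OC)cc1
F13 | step 13 | (1E,2S,3S)-2-(3,5-dihydroxyphenyl)-3-(4-hydroxyphenyl)-1-[(4-hydroxyphenyl)methylidene]-2,3-dihydro-1H-indene-4,6-diol | Oc1ccc(/C=C2/c3cc(O)cc(O)c3[C@H](c3ccc(O)cc3)[C@H]2c2cc(O)cc(O)c2)cc1
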